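# Synthesis proposal for 7-hydroxy-5-methoxy-3-(4-methoxybenzyl)-6-methyl-4-oxo-4H-chromene-8-carbaldehyde (12)

## The problem

The target 12 is a 3-benzylchromone: a 4-pyranone (ring C) fused through C4a–C8a to a benzene ring (ring A) in which every carbon is substituted. Ring A carries OMe at C5, Me at C6, OH at C7 and CHO at C8, and C3 of ring C carries a 4-methoxybenzyl group. There is no stereocentre, so the difficulty is regiochemical. The three oxygens of a phloroglucinol core must end in three different states (methyl ether at C5, free phenol at C7, ring oxygen O1). The two carbon substituents (the formyl group at C8 and the acyl carbon C4 at C4a) must go to defined ring positions.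

Several groups limit the choice of reagents. The free aldehyde between two oxygens excludes hydrides, strong bases and peroxide oxidants. The C5 methyl ether sits peri to the C4 carbonyl and is cleaved by chelating Lewis acids. C2 of the pyranone is opened by hydroxide or amines. The C3–CH2–aryl methylene can slip out of the ring as a benzylidene.

The feature that makes the key step possible is the C2=C3 double bond. C2 is an enol ether carbon on O1 and C3 is the α-carbon of the C4 ketone. Cutting this bond leaves a vinyl ether on the C8a oxygen and an α-methylene ketone on C4a, held ortho to each other and placed for closure of a six-membered ring.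

## Retrosynthesis

**12 from 11 (O–vinyl at C7).** The last cut removes a vinyl group from the C7 oxygen, leading back to 5-methoxy-3-(4-methoxybenzyl)-6-methyl-4-oxo-7-(vinyloxy)-4H-chromene-8-carbaldehyde 11. The two phenols that flank the formyl group cannot be told apart reliably, so both receive the group that the key step needs, and the spectator is removed afterwards with dilute aqueous acid. A benzyl ether would need hydrogenolysis (risk to C2=C3 and the aldehyde) or a boron halide (loss of the C5 methyl ether). An acetal protecting group would require the very differentiation this choice avoids. The forward reaction only has to hydrolyse an aryl vinyl ether without touching the vinylogous ester of ring C.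

**11 from 10 (C2=C3).** The C2=C3 bond is cut as a ring-closing metathesis retron. This gives 4-methoxy-5-[2-(4-methoxybenzyl)acryloyl]-3-methyl-2,6-bis(vinyloxy)benzaldehyde 10. The neighbouring cuts were weighed against it:
- Cutting O1–C2 leads to the classical one-carbon insertion into a 2-hydroxyaryl ketone, which brings a formylating electrophile onto a ring that already carries an aldehyde and a second phenol.
- Cutting C4–C4a or C3–C4 leads to carbonylative chemistry at the most crowded aryl carbon.

The metathesis cut closes ring C at carbon under neutral conditions with all carbons already in place. The precursor is simpler by one ring. The forward reaction must join an aryloxy-substituted carbene to an electron-poor 1,1-disubstituted olefin, and must use only the vinyl ether that lies next to the enone.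

**10 from 8 (exocyclic C=CH2).** The exocyclic methylene is removed as a Mannich retron, giving the saturated ketone 4-methoxy-5-[3-(4-methoxyphenyl)propanoyl]-3-methyl-2,6-bis(vinyloxy)benzaldehyde 8. This cut comes before the O–vinyl cut because an α-methylene ketone next to a free phenol would close to a chromanone by oxa-Michael addition. The forward methylenation must spare two aryl vinyl ethers and a free aldehyde, which argues for an anhydrous iminium acetate and against enolate chemistry.

**8 from 7 (two O–vinyl bonds).** Both O–vinyl bonds are cut together to the bis-phenol 2,6-dihydroxy-4-methoxy-5-[3-(4-methoxyphenyl)propanoyl]-3-methylbenzaldehyde 7. Cutting both saves a protecting-group sequence. The forward reaction is a copper-mediated vinyl transfer from boron at room temperature and must reach two hydrogen-bonded, flanked phenols.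

**7 from 4 and 6 (C4a–C4).** The aryl–acyl bond is cut to 2,6-dihydroxy-4-methoxy-3-methylbenzaldehyde 4 and 3-(4-methoxyphenyl)propanoyl chloride 6, the latter from 3-(4-methoxyphenyl)propanoic acid 5. Compound 4 has one unsubstituted ring carbon, so the Friedel–Crafts acylation has no regiochemical choice. The alternative order (acylate first, formylate later) would leave three chelated phenols that cannot be methylated selectively. The forward reaction must acylate a formyl-bearing but still electron-rich arene without cleaving the methyl ether.

**4 from 3 from 1 (O–Me, then C8–CHO).** The methyl ether is cut to 2,4,6-trihydroxy-3-methylbenzaldehyde 3, and the formyl group is cut to 2-methylphloroglucinol 1. Introducing the aldehyde first is what orders the oxygens. In 3 the hydroxyl para to the formyl group is the only one not hydrogen-bonded to a carbonyl and is the most acidic, and it is the oxygen that must become the C5 methyl ether. The two free positions of 1 are equivalent by symmetry, so formylation gives a single product.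

## Roads not taken

**Alternative 1:** Ring A is cut at C4a–C5 and C8–C8a.
- Forward step: a [4+2] cycloaddition of the ketene acetal diene [(4,4-dimethoxy-3-methylbuta-1,3-dien-2-yl)oxy]trimethylsilane A3 onto the sulfinyl-activated C5=C6 bond of 3-(4-methoxybenzyl)-5-(phenylsulfinyl)-4H-pyran-4-one A2. Syn-elimination of the sulfoxide, loss of one acetal methoxy group and desilylation aromatise the adduct to 7-hydroxy-5-methoxy-3-(4-methoxybenzyl)-6-methyl-4H-chromen-4-one A1. Ortho-formylation of A1 at C8, the only open position, would finish 12.
- Merits: the diene itself fixes which oxygen is a methyl ether and which a phenol, so no phenol has to be differentiated. No aldehyde is carried through the sequence. Cycloadditions of such dienes to sulfinyl-activated enones are a known reaction class. In these three respects this road is stronger than the chosen plan.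
- Weak points: A2 needs a 4-pyranone with a benzyl group on one side and a sulfoxide on the other, which is a regiochemical problem of its own and costs several steps. A3 is a hydrolytically fragile, fully substituted ketene acetal. The fully substituted acetal terminus of A3 must bond to the sulfinyl-bearing carbon of a weakly dienophilic vinylogous ester.
- Comparison: the chosen plan offers a ring A bought nearly complete and elaborated by classical aromatic chemistry, and no sensitive diene. It pays with a key step that has no precedent.

**Alternative 2:** Ring C is cut at C4a–C4, C4–C3 and O1–C2.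
- Forward step: Pd(OAc)2 with 1,4-bis(diphenylphosphino)butane joins 2,6-dihydroxy-5-iodo-4-methoxy-3-methylbenzaldehyde A5 (one iodination from 4), carbon monoxide and 1-methoxy-4-(propa-1,2-dien-1-yl)benzene A6. The product is (E)-7-hydroxy-5-methoxy-3-(4-methoxybenzylidene)-6-methyl-4-oxochromane-8-carbaldehyde A4. Migration of the exocyclic double bond into the ring would then give 12.
- Merits: it is the shortest road, about five steps from 1 against eight. It forms three bonds in one operation and uses a reaction class established for simple 2-iodophenols. On step count and precedent it is better than the chosen plan.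
- Weak points: zerovalent palladium must insert into an iodide flanked by OMe and OH on an electron-rich, fully substituted ring. Carbon monoxide must then insert at that crowded centre faster than the allene adds directly. The phenoxide must attack the CH2 terminus of the π-allyl intermediate and not the aryl-bearing terminus, which would give the 2-aryl-3-methylene isomer. A4 still needs a separate isomerisation.
- Comparison: the chosen plan makes the hindered C4a–C4 bond by acylation at the only open ring position. Its ring closure has a single possible constitution, because O1–C2 exists before closure and the olefin is formed directly in the ring.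

**Alternative 3:** Ring A is cut at C8–C8a, C7–C8, C5–C6 and C4a–C5.
- Forward step: irradiation of 2-(2-diazoacetyl)-5-(4-methoxybenzyl)-4H-pyran-4-one A8 with triisopropyl(prop-1-yn-1-yloxy)silane A9. A Wolff rearrangement gives a pyranyl ketene, which undergoes [2+2] addition to the ynol ether, four-electron ring opening and six-electron closure. The product is 5-hydroxy-3-(4-methoxybenzyl)-6-methyl-7-(triisopropylsilyloxy)-4H-chromen-4-one A7.
- Merits: the mechanism dictates the substitution pattern of ring A. The two oxygens arrive differentiated (one free, one silylated). The benzannulation is a known reaction class. In regiochemical certainty it is better than the chosen plan.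
- Weak points: A7 has C5 as a chelated phenol and C8 unsubstituted, so three further operations are needed (methylation of the chelated hydroxyl, desilylation, formylation). A8 needs a 5-benzyl-4-pyranone-2-carboxylic acid and a diazo transfer sequence. The pyranone chromophore absorbs in the irradiation window and has its own photochemistry.
- Comparison: this is the longest road. The chosen plan is shorter and uses a commercial ring A, at the price of one selective methylation and an untested ring closure.

Key step: step 7

## Route

Remark on the chemistry: the target has no stereocentre; the Mannich base 9 forms as a racemate and its configuration is lost in the elimination.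

Step 1
Reactants: 1 2-methylbenzene-1,3,5-triol (2-methylphloroglucinol)
Product: 3 2,4,6-trihydroxy-3-methylbenzaldehyde, via aryl iminium chloride 2 (not isolated)
Conditions: POCl3 (1.1 equiv), DMF (1.2 equiv), EtOAc, 0 °C → rt; then H2O, 50 °C
Reagents that add atoms: N,N-dimethylformamide, CN(C)C=O; water, O
Why: Vilsmeier–Haack formylation: the two unsubstituted positions of 1 are equivalent by symmetry, so the chloroiminium ion gives a single iminium salt 2, whose deactivated ring should resist a second formylation when one equivalent of reagent is used; water hydrolyses 2 to the aldehyde.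

Step 2
Reactants: 3 2,4,6-trihydroxy-3-methylbenzaldehyde
Product: 4 2,6-dihydroxy-4-methoxy-3-methylbenzaldehyde
Conditions: Me2SO4 (1.0 equiv), K2CO3 (1.05 equiv), acetone, 0 °C → rt
Reagents that add atoms: dimethyl sulfate, COS(=O)(=O)OC
Why: Regioselective Williamson-type O-methylation: the C4 hydroxyl, para to the formyl group, is the most acidic and the only one not hydrogen-bonded to the carbonyl, so one equivalent of base and of dimethyl sulfate should etherify it alone; the hard sulfate electrophile in an aprotic solvent favours O- over C-methylation at C5.

Step 3
Reactants: 5 3-(4-methoxyphenyl)propanoic acid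
Product: 6 3-(4-methoxyphenyl)propanoyl chloride
Conditions: (COCl)2 (1.2 equiv), DMF (cat.), CH2Cl2, 0 °C → rt; concentrate
Reagents that add atoms: oxalyl chloride, ClC(=O)C(=O)Cl
Why: Acid chloride formation through the chloroiminium species generated from DMF and oxalyl chloride; the by-products are gases and the crude chloride is used directly.

Step 4
Reactants: 4 2,6-dihydroxy-4-methoxy-3-methylbenzaldehyde; 6 3-(4-methoxyphenyl)propanoyl chloride
Product: 7 2,6-dihydroxy-4-methoxy-5-[3-(4-methoxyphenyl)propanoyl]-3-methylbenzaldehyde
Conditions: AlCl3 (3.5 equiv), CH2Cl2–MeNO2, 0 °C → rt; then ice, 1 M HCl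
Reagents that add atoms: none
Why: Friedel–Crafts acylation: C5 is the only unsubstituted ring carbon and lies ortho to the methoxy and one hydroxyl group, para to the other hydroxyl and meta to the formyl group, so the regiochemistry is fixed and the ring remains nucleophilic enough. Nitromethane-moderated AlCl3 at or below room temperature and a short reaction time are chosen so that the new ketone does not assist cleavage of the neighbouring methyl ether.

Step 5
Reactants: 7 2,6-dihydroxy-4-methoxy-5-[3-(4-methoxyphenyl)propanoyl]-3-methylbenzaldehyde
Product: 8 4-methoxy-5-[3-(4-methoxyphenyl)propanoyl]-3-methyl-2,6-bis(vinyloxy)benzaldehyde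
Conditions: Cu(OAc)2 (2.5 equiv), 2,4,6-trivinylcyclotriboroxane·pyridine (1.5 equiv), pyridine (10 equiv), 4 Å MS, CH2Cl2, dry air, rt
Reagents that add atoms: 2,4,6-trivinylcyclotriboroxane–pyridine complex, C=CB1OB(C=C)OB(C=C)O1.c1ccncc1
Why: Chan–Lam-type oxidative C–O coupling: the divalent copper phenoxide takes a vinyl group from boron and reductive elimination from the oxidised copper centre forms the aryl vinyl ether at room temperature, conditions that leave the aldehyde and the enolisable ketone alone. Both hydroxyls are vinylated on purpose, since they cannot be told apart and only the one next to the acyl group can take part in step 7.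

Step 6
Reactants: 8 4-methoxy-5-[3-(4-methoxyphenyl)propanoyl]-3-methyl-2,6-bis(vinyloxy)benzaldehyde
Product: 10 4-methoxy-5-[2-(4-methoxybenzyl)acryloyl]-3-methyl-2,6-bis(vinyloxy)benzaldehyde, via Mannich base 9 (not isolated)
Conditions: CH2(NMe2)2 (4 equiv), Ac2O (6 equiv), BHT (cat.), DMF, rt → 70 °C
Reagents that add atoms: bis(dimethylamino)methane, CN(C)CN(C)C
Why: Mannich α-methylenation of an aryl alkyl ketone: the aminal and Ac2O generate the iminium acetate [Me2N=CH2]OAc, the ketone enol adds to it, and the racemic Mannich base 9 loses dimethylamine (taken up by Ac2O) to give the 1,1-disubstituted enone. The medium is anhydrous and free of strong acid or base, so the aryl vinyl ethers and the non-enolisable aldehyde should persist, and with both phenols capped no oxa-Michael closure to a chromanone can occur.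

Step 7
Reactants: 10 4-methoxy-5-[2-(4-methoxybenzyl)acryloyl]-3-methyl-2,6-bis(vinyloxy)benzaldehyde
Product: 11 5-methoxy-3-(4-methoxybenzyl)-6-methyl-4-oxo-7-(vinyloxy)-4H-chromene-8-carbaldehyde
Conditions: (H2IMes)Cl2Ru(=CH-C6H4-2-OiPr) (second-generation Hoveyda–Grubbs catalyst, 10 mol % in two portions), 1,4-benzoquinone (20 mol %), PhMe (0.005 M), 80 °C, Ar sparge
Reagents that add atoms: none
Why: Proposed new method: ring-closing metathesis between an aryl vinyl ether and an α-methylene aryl ketone to give a 4-pyranone has not been shown; the closest known reaction type is the ring-closing enol ether–olefin metathesis of aryl vinyl ethers to benzofurans and 4H-chromenes with ruthenium N-heterocyclic carbene catalysts. The ruthenium alkylidene should first exchange with the electron-rich vinyl ether on the future O1 to give an aryloxycarbene, Ru=CH–OAr, which then adds intramolecularly to the enone so that ruthenium takes the unsubstituted CH2 terminus and the carbene carbon bonds to the fully substituted carbon. Cycloreversion of the ruthenacyclobutane forms C2=C3 and releases Ru=CH2, which re-enters the cycle by exchange with another vinyl ether. Ring C closes as a six-membered ring with the new double bond endocyclic, and the vinylogous ester stabilisation of the 4-pyranone together with loss of ethylene should make the closure irreversible. No stereocentre is formed. The selectivity needed is between the two vinyl ethers and between closure and oligomerisation: only the vinyl ether flanked by the acyl group has an olefin within reach (a carbene formed at the other one can only pass ruthenium on by degenerate exchange), and high dilution suppresses intermolecular coupling. 1,4-Benzoquinone is added to intercept ruthenium hydrides that would move the exocyclic methylene into conjugation with the arene, and the aldehyde, ketone and aryl ethers are inert to the catalyst.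

Step 8
Reactants: 11 5-methoxy-3-(4-methoxybenzyl)-6-methyl-4-oxo-7-(vinyloxy)-4H-chromene-8-carbaldehyde
Product: 12 7-hydroxy-5-methoxy-3-(4-methoxybenzyl)-6-methyl-4-oxo-4H-chromene-8-carbaldehyde
Conditions: 1 M HCl, THF, 40 °C
Reagents that add atoms: none
Why: Acid-catalysed hydrolysis of an aryl vinyl ether: protonation at the terminal carbon, hydration of the oxocarbenium ion and collapse of the hemiacetal release the phenol and acetaldehyde. The ring C enol ether is a vinylogous ester and far less basic, and the methyl ethers, the aldehyde and the benzyl group are stable to dilute protic acid.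

## Compound list

1 | 2-methylbenzene-1,3,5-triol (2-methylphloroglucinol) | Cc1c(O)cc(O)cc1O | starting material
2 | N-methyl-N-[(2,4,6-trihydroxy-3-methylphenyl)methylidene]methanaminium chloride | Cc1c(O)cc(O)c(C=[N+](C)C)c1O.[Cl-] | intermediate (not isolated)
3 | 2,4,6-trihydroxy-3-methylbenzaldehyde | Cc1c(O)cc(O)c(C=O)c1O | intermediate
4 | 2,6-dihydroxy-4-methoxy-3-methylbenzaldehyde | COc1cc(O)c(C=O)c(O)c1C | intermediate
5 | 3-(4-methoxyphenyl)propanoic acid | COc1ccc(CCC(=O)O)cc1 | starting material
6 | 3-(4-methoxyphenyl)propanoyl chloride | COc1ccc(CCC(=O)Cl)cc1 | intermediate
7 | 2,6-dihydroxy-4-methoxy-5-[3-(4-methoxyphenyl)propanoyl]-3-methylbenzaldehyde | COc1ccc(CCC(=O)c2c(O)c(C=O)c(O)c(C)c2OC)cc1 | intermediate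
8 | 4-methoxy-5-[3-(4-methoxyphenyl)propanoyl]-3-methyl-2,6-bis(vinyloxy)benzaldehyde | COc1ccc(CCC(=O)c2c(OC=C)c(C=O)c(OC=C)c(C)c2OC)cc1 | intermediate
9 | 5-[3-(dimethylamino)-2-(4-methoxybenzyl)propanoyl]-4-methoxy-3-methyl-2,6-bis(vinyloxy)benzaldehyde (racemic) | COc1ccc(CC(CN(C)C)C(=O)c2c(OC=C)c(C=O)c(OC=C)c(C)c2OC)cc1 | intermediate (not isolated)
10 | 4-methoxy-5-[2-(4-methoxybenzyl)acryloyl]-3-methyl-2,6-bis(vinyloxy)benzaldehyde | COc1ccc(CC(=C)C(=O)c2c(OC=C)c(C=O)c(OC=C)c(C)c2OC)cc1 | intermediate
11 | 5-methoxy-3-(4-methoxybenzyl)-6-methyl-4-oxo-7-(vinyloxy)-4H-chromene-8-carbaldehyde | COc1ccc(Cc2coc3c(C=O)c(OC=C)c(C)c(OC)c3c2=O)cc1 | intermediate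
12 | 7-hydroxy-5-methoxy-3-(4-methoxybenzyl)-6-methyl-4-oxo-4H-chromene-8-carbaldehyde | COc1ccc(Cc2coc3c(C=O)c(O)c(C)c(OC)c3c2=O)cc1 | target

## Step count and risk

Total step count: 8. Longest linear sequence: 7 steps (steps 1, 2, 4, 5, 6, 7 and 8, from 1 to 12); step 3 is a one-step side branch.

**Step 7 (key step, proposed new method).**
- Most likely failure: the catalyst is held as an aryloxycarbene that does not add to the electron-poor, 1,1-disubstituted enone. Slow thermal decay of that carbene to ruthenium hydrides then drives migration of the exocyclic methylene into conjugation. Intermolecular coupling takes over if the concentration is raised to compensate.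
- Fallback (known chemistry): set out from 7 and heat it with N,N-dimethylformamide dimethyl acetal in toluene. This condenses the ketone α-methylene to the enaminone (E)-5-[3-(dimethylamino)-2-(4-methoxybenzyl)acryloyl]-2,6-dihydroxy-4-methoxy-3-methylbenzaldehyde F1. On brief acid treatment the hydroxyl next to the acyl group closes ring C by conjugate addition and loss of dimethylamine. This is the established enaminone route to 3-substituted chromones. It comes back to the route at 12 and bypasses 8, 10 and 11.

**Step 5 (bis-vinylation).**
- Most likely failure: incomplete vinylation of the hydroxyl flanked by both carbonyl groups. Both phenols bind divalent copper as stable chelates with their ortho carbonyls, and vinyl transfer to such electron-poor, hindered phenoxides is slow, so mono-vinylated material would accumulate.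
- Fallback: set out from 7 and alkylate both phenols under Mitsunobu conditions (2-(phenylselanyl)ethanol, PPh3, diisopropyl azodicarboxylate). This gives 4-methoxy-5-[3-(4-methoxyphenyl)propanoyl]-3-methyl-2,6-bis[2-(phenylselanyl)ethoxy]benzaldehyde F2. Oxidation with NaIO4 gives the bis-selenoxide 4-methoxy-5-[3-(4-methoxyphenyl)propanoyl]-3-methyl-2,6-bis[2-(phenylseleninyl)ethoxy]benzaldehyde F3. Warming F3 with NaHCO3 brings about syn-elimination to both vinyl ethers and returns to the route at 8.

**Step 4 (Friedel–Crafts acylation).**
- Most likely failure: chelation-assisted loss of the methyl ether once the ketone is in place, and self-acylation of the anisole ring of 6 competing with the formyl-deactivated arene.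
- Fallback: set out from 4 and esterify the less hindered hydroxyl with 6 (pyridine, 0 °C) to the aryl ester 2-formyl-3-hydroxy-5-methoxy-4-methylphenyl 3-(4-methoxyphenyl)propanoate F4. A photo-Fries rearrangement (254 nm, MeCN) should then deliver the acyl group to the only open ring carbon without any Lewis acid, returning to the route at 7.

**Step 6 (α-methylenation).**
- Most likely failure: sluggish enolisation of the twisted, doubly ortho-substituted aryl ketone, allowing the iminium ion to attack a vinyl ether, or re-addition of amine to the enone.
- Fallback: set out from 8 and carry out a base-catalysed aldol reaction with aqueous formaldehyde (K2CO3 cat., THF) to the hydroxymethyl ketone 5-[3-hydroxy-2-(4-methoxybenzyl)propanoyl]-4-methoxy-3-methyl-2,6-bis(vinyloxy)benzaldehyde F5. Mesylation (MsCl, Et3N) gives 3-[3-formyl-6-methoxy-5-methyl-2,4-bis(vinyloxy)phenyl]-2-(4-methoxybenzyl)-3-oxopropyl methanesulfonate F6, which eliminates in the same flask with excess amine and returns to the route at 10.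

**Step 2 (selective methylation).**
- Most likely failure: over-methylation at one of the chelated hydroxyls, or C-methylation at the free ring carbon.
- Fallback: set out from 3 and carry out a Mitsunobu methylation (MeOH, PPh3, diisopropyl azodicarboxylate, THF). This activates the alcohol instead of the phenoxide and selects the most acidic, non-chelated hydroxyl. It returns to the route at 4 and makes no compound outside the list (F0).

## Further compounds

F1 | step 7 | (E)-5-[3-(dimethylamino)-2-(4-methoxybenzyl)acryloyl]-2,6-dihydroxy-4-methoxy-3-methylbenzaldehyde | CN(C)/C=C(\Cc1ccc(OC)cc1)C(=O)c1c(O)c(C=O)c(O)c(C)c1OC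
F2 | step 5 | 4-methoxy-5-[3-(4-methoxyphenyl)propanoyl]-3-methyl-2,6-bis[2-(phenylselanyl)ethoxy]benzaldehyde | COc1ccc(CCC(=O)c2c(OCC[Se]c3ccccc3)c(C=O)c(OCC[Se]c3ccccc3)c(C)c2OC)cc1
F3 | step 5 | 4-methoxy-5-[3-(4-methoxyphenyl)propanoyl]-3-methyl-2,6-bis[2-(phenylseleninyl)ethoxy]benzaldehyde (mixture of isomers at selenium) | COc1ccc(CCC(=O)c2c(OCC[Se](=O)c3ccccc3)c(C=O)c(OCC[Se](=O)c3ccccc3)c(C)c2OC)cc1
F4 | step 4 | 2-formyl-3-hydroxy-5-methoxy-4-methylphenyl 3-(4-methoxyphenyl)propanoate | COc1ccc(CCC(=O)Oc2cc(OC)c(C)c(O)c2C=O)cc1
F5 | step 6 | 5-[3-hydroxy-2-(4-methoxybenzyl)propanoyl]-4-methoxy-3-methyl-2,6-bis(vinyloxy)benzaldehyde (racemic) | COc1ccc(CC(CO)C(=O)c2c(OC=C)c(C=O)c(OC=C)c(C)c2OC)cc1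
F6 | step 6 | 3-[3-formyl-6-methoxy-5-methyl-2,4-bis(vinyloxy)phenyl]-2-(4-methoxybenzyl)-3-oxopropyl methanesulfonate (racemic) | COc1ccc(CC(COS(C)(=O)=O)C(=O)c2c(OC=C)c(C=O)c(OC=C)c(C)c2OC)cc1
F0 | step 2 | none | none
A1 | alternative 1 | 7-hydroxy-5-methoxy-3-(4-methoxybenzyl)-6-methyl-4H-chromen-4-one | COc1ccc(Cc2coc3cc(O)c(C)c(OC)c3c2=O)cc1
A2 | alternative 1 | 3-(4-methoxybenzyl)-5-(phenylsulfinyl)-4H-pyran-4-one (racemic at sulfur) | COc1ccc(Cc2cocc(S(=O)c3ccccc3)c2=O)cc1
A3 | alternative 1 | [(4,4-dimethoxy-3-methylbuta-1,3-dien-2-yl)oxy]trimethylsilane | COC(OC)=C(C)C(=C)O[Si](C)(C)C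
A4 | alternative 2 | (E)-7-hydroxy-5-methoxy-3-(4-methoxybenzylidene)-6-methyl-4-oxochromane-8-carbaldehyde | COc1ccc(/C=C2\COc3c(C=O)c(O)c(C)c(OC)c3C2=O)cc1
A5 | alternative 2 | 2,6-dihydroxy-5-iodo-4-methoxy-3-methylbenzaldehyde | COc1c(C)c(O)c(C=O)c(O)c1I
A6 | alternative 2 | 1-methoxy-4-(propa-1,2-dien-1-yl)benzene | COc1ccc(C=C=C)cc1
A7 | alternative 3 | 5-hydroxy-3-(4-methoxybenzyl)-6-methyl-7-(triisopropylsilyloxy)-4H-chromen-4-one | COc1ccc(Cc2coc3cc(O[Si](C(C)C)(C(C)C)C(C)C)c(C)c(O)c3c2=O)cc1
A8 | alternative 3 | 2-(2-diazoacetyl)-5-(4-methoxybenzyl)-4H-pyran-4-one | COc1ccc(Cc2coc(C(=O)C=[N+]=[N-])cc2=O)cc1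
A9 | alternative 3 | triisopropyl(prop-1-yn-1-yloxy)silane | CC#CO[Si](C(C)C)(C(C)C)C(C)C
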